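**Retrosyn­thetic overview**
1. The target is a 1,2-dioxane propanoate (ring B) joined by a CH2CH2 link to a cyclohexane (ring A) whose C1 carries OH, C2 two methyls and C6 an exocyclic CH2.
2. Enabling feature: in ring A the quaternary C2(CH3)2 is bonded to C1, and C1 lies between C6 (a masked ketone) and the side-chain CH2 (a masked ester carbon). Ring A is thus a prenyl unit joined to an acetoacetate, and its C4–C5 and C1–C2 bonds are cut together in a [3+3] step that copies head-to-tail prenyl transfer followed by cyclase closure.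
3. After the annulation: C1–OH by catalytic asymmetric α-hydroxylation, C6=CH2 by methylenation, ester → spiro-epoxide, which the dianion of 4-methylpent-4-en-1-ol opens to add the link and C6–C3 of ring B.
4. Ring B last: an Evans syn-aldol sets the propanoate stereodiad, SN2 of a mesylate by hydroperoxide (inversion) makes O–C3, and 6-exo cycloperoxymercuration–demercuration makes O–C6 and the 6-methyl; oxidation and esterification finish.
5. Order of ring formation: ring A (step 1), then ring B (step 14).

Key step: step 1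

Remark: 1, 2, 10 and 15 are bought. In step 2 the alkaloid that favours the (1S)-alcohol is identified by a trial run.

**Step 1**
Reactants: 1 1-bromo-3-methylbut-2-ene; 2 1-methoxy-1,3-bis(trimethylsilyloxy)buta-1,3-diene
Product: 5 methyl 2,2-dimethyl-6-oxocyclohexane-1-carboxylate (racemic), via silyl enol ether 3 (not isolated), via keto ester 4 (not isolated)
Conditions: ZnBr2 (20 mol %), CH2Cl2, −30 → 0 °C; then MeOH (2 equiv), TfOH (10 mol %), 0 °C → rt, same flask
Reagents that add atoms: none
Why: Proposed new method: ZnBr2 ionises 1 to the prenyl cation, which is captured at its unhindered CH2 terminus by the terminal carbon of the bis-silyl dienol ether 2 (loss of Me3SiBr) to give 3 and the C4–C5 bond; methanol then strips the silyl groups as Me3SiOMe and releases HBr, which together with TfOH protonates the trisubstituted alkene of 4 in the Markovnikov sense, and the enol carbon between the two carbonyl groups attacks the tertiary cation to form the C1–C2 bond. The closest known reaction types are the Lewis-acid [3+3] cyclisations of 1,3-bis(silyl enol ethers) with 1,3-dielectrophiles, the ZnBr2-catalysed prenylation of silyl enol ethers and the acid-mediated olefin cyclisation of unsaturated β-keto esters to 2-carbalkoxy-3,3-dimethylcyclohexanones; new is their fusion into one operation in which prenyl bromide serves as a 1,3-dielectrophile. The single ring closes in a 6-(enolendo)-exo-trig mode onto the tertiary cation (formally a Markovnikov 6-endo hydroalkylation of the alkene). The one stereocentre created, C1, forms racemic and stays enolisable, so no control is needed here; it is fixed in step 2. The step needs terminal rather than internal attack of the dienol ether, attack at the primary rather than the tertiary allyl terminus, and C- rather than O-alkylation in the closure: the first follows from the higher nucleophilicity of the terminal carbon of the bis-silyl diene, the second from the steric difference between the two cation termini, and the third from the reversibility of O-alkylation under acid. The sequence mirrors head-to-tail prenyl transfer followed by cyclase-type closure.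

**Step 2**
Reactants: 5 methyl 2,2-dimethyl-6-oxocyclohexane-1-carboxylate
Product: 6 methyl (1S)-1-hydroxy-2,2-dimethyl-6-oxocyclohexane-1-carboxylate
Conditions: cumene hydroperoxide (1.2 equiv), dihydroquinine or dihydroquinidine (20 mol %, pseudo-enantiomer chosen for the (1S)-alcohol), CH2Br2, rt
Reagents that add atoms: cumene hydroperoxide, CC(C)(OO)c1ccccc1
Why: Organocatalytic enantioselective α-hydroxylation of a cyclic β-keto ester: the alkaloid forms a chiral ammonium enolate ion pair from the enolisable C1 and delivers the peroxide oxygen to one enolate face, so the (1S)-carbinol is set under catalyst control.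

**Step 3**
Reactants: 6 methyl (1S)-1-hydroxy-2,2-dimethyl-6-oxocyclohexane-1-carboxylate
Product: 7 methyl (1S)-1-hydroxy-2,2-dimethyl-6-methylidenecyclohexane-1-carboxylate
Conditions: Zn, CH2Br2, TiCl4 (reagent preformed in THF), then 6, CH2Cl2, 0 °C → rt
Reagents that add atoms: dibromomethane, BrCBr
Why: Takai–Lombardo methylenation: the non-basic titanium–zinc methylene reagent converts the hindered ketone into the exocyclic alkene without touching the ester and without the α-ketol rearrangement that basic ylides would provoke; C1 is not involved.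

**Step 4**
Reactants: 7 methyl (1S)-1-hydroxy-2,2-dimethyl-6-methylidenecyclohexane-1-carboxylate
Product: 8 (1S)-1-(hydroxymethyl)-2,2-dimethyl-6-methylidenecyclohexan-1-ol
Conditions: LiAlH4, THF, 0 °C → rt; aq NaOH work-up
Reagents that add atoms: none
Why: Hydride reduction of the ester to the primary alcohol; the isolated alkene and the C1 stereocentre are untouched.

**Step 5**
Reactants: 8 (1S)-1-(hydroxymethyl)-2,2-dimethyl-6-methylidenecyclohexan-1-ol
Product: 9 (3S)-4,4-dimethyl-8-methylidene-1-oxaspiro[2.5]octane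
Conditions: NaH (2.2 equiv), 1-(p-toluenesulfonyl)imidazole, THF, 0 °C → rt
Reagents that add atoms: none
Why: One-pot epoxide formation from a 1,2-diol: the primary alkoxide is sulfonylated selectively and the tertiary alkoxide closes by 3-exo-tet displacement, so the C–O bond at the stereocentre is never broken (retention).

**Step 6**
Reactants: 9 (3S)-4,4-dimethyl-8-methylidene-1-oxaspiro[2.5]octane; 10 4-methylpent-4-en-1-ol
Product: 12 (1S)-1-(6-hydroxy-3-methylidenehexyl)-2,2-dimethyl-6-methylidenecyclohexan-1-ol, via allyllithium alkoxide 11 (not isolated)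
Conditions: 10, n-BuLi (2.2 equiv), TMEDA, Et2O–hexane, 0 °C → rt; then 9, THF, −78 → 0 °C
Reagents that add atoms: none
Why: Allylic lithiation of the 2-methylallyl unit of the alkoxide gives a 2-substituted allyl anion whose two CH2 termini are equivalent; as a hard organolithium it should open the epoxide by direct SN2 at the unhindered CH2 rather than SN2′ at the exocyclic methylene, leaving the carbinol stereocentre untouched.

**Step 7**
Reactants: 12 (1S)-1-(6-hydroxy-3-methylidenehexyl)-2,2-dimethyl-6-methylidenecyclohexan-1-ol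
Product: 13 bis(triethylsilyl) ether of 12
Conditions: Et3SiOTf (2.5 equiv), 2,6-lutidine, CH2Cl2, −78 → 0 °C
Reagents that add atoms: triethylsilyl trifluoromethanesulfonate, CC[Si](CC)(CC)OS(=O)(=O)C(F)(F)F
Why: Silyl triflate silylation protects both hydroxyls, including the hindered tertiary one, which must not compete as a nucleophile in step 14.

**Step 8**
Reactants: 13 bis(triethylsilyl) ether of 12
Product: 14 6-[(1S)-2,2-dimethyl-6-methylidene-1-(triethylsilyloxy)cyclohexyl]-4-methylidenehexanal
Conditions: (COCl)2, DMSO, CH2Cl2, −78 °C; then Et3N, −78 → 0 °C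
Reagents that add atoms: none
Why: Swern oxidation cleaves and oxidises a primary triethylsilyl ether directly to the aldehyde while the hindered tertiary silyl ether survives.

**Step 9**
Reactants: 14 6-[(1S)-2,2-dimethyl-6-methylidene-1-(triethylsilyloxy)cyclohexyl]-4-methylidenehexanal; 15 (4S)-4-benzyl-3-propanoyl-1,3-oxazolidin-2-one
Product: 17 (4S)-4-benzyl-3-[(2S,3R)-8-[(1S)-2,2-dimethyl-6-methylidene-1-(triethylsilyloxy)cyclohexyl]-3-hydroxy-2-methyl-6-methylideneoctanoyl]-1,3-oxazolidin-2-one, via boron enolate 16 (not isolated)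
Conditions: 15, n-Bu2BOTf, i-Pr2NEt, CH2Cl2, 0 °C; then 14, −78 → 0 °C; pH 7 buffer–MeOH work-up
Reagents that add atoms: none
Why: Evans syn-aldol: the (Z)-boron enolate reacts through a Zimmerman–Traxler chair in which the benzyl group of the auxiliary shields one enolate face, giving the (2S,3R) syn adduct under reagent control.

**Step 10**
Reactants: 17 Evans aldol adduct
Product: 18 (2R,3R)-8-[(1S)-2,2-dimethyl-6-methylidene-1-(triethylsilyloxy)cyclohexyl]-2-methyl-6-methylideneoctane-1,3-diol
Conditions: LiBH4, MeOH (1 equiv), THF, 0 °C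
Reagents that add atoms: none
Why: Reductive removal of the oxazolidinone gives the 1,3-diol without epimerisation; the descriptor at C2 changes only because the substituent priorities change.

**Step 11**
Reactants: 18 the 1,3-diol
Product: 19 (2R,3R)-1-[tert-butyl(diphenyl)silyloxy]-8-[(1S)-2,2-dimethyl-6-methylidene-1-(triethylsilyloxy)cyclohexyl]-2-methyl-6-methylideneoctan-3-ol
Conditions: t-BuPh2SiCl, imidazole, CH2Cl2, 0 °C
Reagents that add atoms: tert-butyl(chloro)diphenylsilane, CC(C)(C)[Si](Cl)(c1ccccc1)c1ccccc1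
Why: Sterically controlled silylation of the primary hydroxyl leaves the secondary one free.

**Step 12**
Reactants: 19 the secondary alcohol
Product: 20 methanesulfonate of 19, (3R)
Conditions: MsCl, Et3N, CH2Cl2, −20 → 0 °C
Reagents that add atoms: methanesulfonyl chloride, CS(=O)(=O)Cl
Why: Sulfonylation at oxygen activates C3 with retention of configuration.

**Step 13**
Reactants: 20 the (3R)-mesylate
Product: 21 tert-butyl{[(2R,3S)-8-[(1S)-2,2-dimethyl-6-methylidene-1-(triethylsilyloxy)cyclohexyl]-3-hydroperoxy-2-methyl-6-methylideneoctyl]oxy}diphenylsilane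
Conditions: 50 % aq H2O2 (excess), KOH, MeOH–THF, 0 °C → rt
Reagents that add atoms: hydrogen peroxide, OO
Why: SN2 displacement of the secondary mesylate by the weakly basic, α-effect hydroperoxide anion with inversion turns the (3R)-mesylate into the (3S)-hydroperoxide; with C1 at the alcohol level no enolate-driven β-elimination is possible.

**Step 14**
Reactants: 21 the (3S)-hydroperoxide
Product: 23 tert-butyl{(2R)-2-[(3S,6R)-6-{2-[(1S)-2,2-dimethyl-6-methylidene-1-(triethylsilyloxy)cyclohexyl]ethyl}-6-methyl-1,2-dioxan-3-yl]propoxy}diphenylsilane, via organomercurial 22 (not isolated)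
Conditions: Hg(OCOCF3)2, CH2Cl2, −20 °C; then NaBH4, 3 M aq NaOH, 0 °C
Reagents that add atoms: none
Why: Cycloperoxymercuration–demercuration: Markovnikov, anti 6-exo-trig attack of the hydroperoxide on the mercurinium ion of the chain alkene (the shielded ring methylene has no tethered nucleophile), then hydride replaces mercury to give the 6-methyl group; C6 is set in a chair transition state with the C3 side chain and the bulky mercurated CH2 both equatorial, so the chain is axial and cis to the C3 substituent, (6R), the minor C6 epimer being removed by chromatography.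

**Step 15**
Reactants: 23 the bis-silyl ether
Product: 24 (2R)-2-[(3S,6R)-6-{2-[(1S)-1-hydroxy-2,2-dimethyl-6-methylidenecyclohexyl]ethyl}-6-methyl-1,2-dioxan-3-yl]propan-1-ol
Conditions: Bu4NF, THF, 0 °C → rt
Reagents that add atoms: none
Why: Fluoride cleaves both silyl ethers; the dialkyl peroxide tolerates these conditions and no stereocentre is touched.

**Step 16**
Reactants: 24 the diol
Product: 25 (2S)-2-[(3S,6R)-6-{2-[(1S)-1-hydroxy-2,2-dimethyl-6-methylidenecyclohexyl]ethyl}-6-methyl-1,2-dioxan-3-yl]propanoic acid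
Conditions: TEMPO (cat.), PhI(OAc)2, MeCN–H2O (pH 7 buffer), rt
Reagents that add atoms: water, O
Why: Oxoammonium-mediated oxidation takes the primary alcohol through the aldehyde hydrate to the acid, and leaves the tertiary allylic alcohol, the alkene and the peroxide alone; the neutral medium should preserve the α-stereocentre.

**Step 17**
Reactants: 25 the acid
Product: 26 methyl (2S)-2-[(3S,6R)-6-{2-[(1S)-1-hydroxy-2,2-dimethyl-6-methylidenecyclohexyl]ethyl}-6-methyl-1,2-dioxan-3-yl]propanoate (target, CNP0255906.1)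
Conditions: Me3SiCHN2, MeOH–toluene, 0 °C
Reagents that add atoms: (trimethylsilyl)diazomethane, C[Si](C)(C)C=[N+]=[N-]
Why: Esterification by O-methylation of the carboxylate under non-basic conditions avoids epimerisation at C2 and retro-oxa-Michael opening of the β-peroxy ester.

**Compound list**
1 | 1-bromo-3-methylbut-2-ene | CC(C)=CCBr | starting material
2 | 1-methoxy-1,3-bis(trimethylsilyloxy)buta-1,3-diene | C=C(O[Si](C)(C)C)C=C(OC)O[Si](C)(C)C | starting material
3 | methyl (2Z)-7-methyl-3-(trimethylsilyloxy)octa-2,6-dienoate (not isolated) | COC(=O)/C=C(/CCC=C(C)C)O[Si](C)(C)C | intermediate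
4 | methyl 7-methyl-3-oxooct-6-enoate (not isolated) | COC(=O)CC(=O)CCC=C(C)C | intermediate
5 | methyl 2,2-dimethyl-6-oxocyclohexane-1-carboxylate (racemic) | COC(=O)C1C(=O)CCCC1(C)C | intermediate
6 | methyl (1S)-1-hydroxy-2,2-dimethyl-6-oxocyclohexane-1-carboxylate | O=C1CCCC(C)(C)[C@@]1(O)C(=O)OC | intermediate
7 | methyl (1S)-1-hydroxy-2,2-dimethyl-6-methylidenecyclohexane-1-carboxylate | C=C1CCCC(C)(C)[C@@]1(O)C(=O)OC | intermediate
8 | (1S)-1-(hydroxymethyl)-2,2-dimethyl-6-methylidenecyclohexan-1-ol | C=C1CCCC(C)(C)[C@@]1(O)CO | intermediate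
9 | (3S)-4,4-dimethyl-8-methylidene-1-oxaspiro[2.5]octane | C=C1CCCC(C)(C)[C@@]12CO2 | intermediate
10 | 4-methylpent-4-en-1-ol | C=C(C)CCCO | starting material
11 | O,C-dilithio derivative of 10, 2-(3-lithiooxypropyl)allyllithium (not isolated) | [Li]CC(=C)CCCO[Li] | intermediate
12 | (1S)-1-(6-hydroxy-3-methylidenehexyl)-2,2-dimethyl-6-methylidenecyclohexan-1-ol | C=C1CCCC(C)(C)[C@@]1(O)CCC(=C)CCCO | intermediate
13 | bis(triethylsilyl) ether of 12 | C=C1CCCC(C)(C)[C@@]1(O[Si](CC)(CC)CC)CCC(=C)CCCO[Si](CC)(CC)CC | intermediate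
14 | 6-[(1S)-2,2-dimethyl-6-methylidene-1-(triethylsilyloxy)cyclohexyl]-4-methylidenehexanal | C=C1CCCC(C)(C)[C@@]1(O[Si](CC)(CC)CC)CCC(=C)CCC=O | intermediate
15 | (4S)-4-benzyl-3-propanoyl-1,3-oxazolidin-2-one | CCC(=O)N1[C@@H](Cc2ccccc2)COC1=O | starting material
16 | (Z)-dibutylboron enolate of 15 (not isolated) | C/C=C(\OB(CCCC)CCCC)N1[C@@H](Cc2ccccc2)COC1=O | intermediate
17 | (4S)-4-benzyl-3-[(2S,3R)-8-[(1S)-2,2-dimethyl-6-methylidene-1-(triethylsilyloxy)cyclohexyl]-3-hydroxy-2-methyl-6-methylideneoctanoyl]-1,3-oxazolidin-2-one | C=C1CCCC(C)(C)[C@@]1(O[Si](CC)(CC)CC)CCC(=C)CC[C@H]([C@H](C)C(=O)N1[C@@H](Cc2ccccc2)COC1=O)O | intermediate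
18 | (2R,3R)-8-[(1S)-2,2-dimethyl-6-methylidene-1-(triethylsilyloxy)cyclohexyl]-2-methyl-6-methylideneoctane-1,3-diol | C=C1CCCC(C)(C)[C@@]1(O[Si](CC)(CC)CC)CCC(=C)CC[C@H]([C@H](C)CO)O | intermediate
19 | (2R,3R)-1-[tert-butyl(diphenyl)silyloxy]-8-[(1S)-2,2-dimethyl-6-methylidene-1-(triethylsilyloxy)cyclohexyl]-2-methyl-6-methylideneoctan-3-ol | C=C1CCCC(C)(C)[C@@]1(O[Si](CC)(CC)CC)CCC(=C)CC[C@H]([C@H](C)CO[Si](c1ccccc1)(c1ccccc1)C(C)(C)C)O | intermediate
20 | (2R,3R)-1-[tert-butyl(diphenyl)silyloxy]-8-[(1S)-2,2-dimethyl-6-methylidene-1-(triethylsilyloxy)cyclohexyl]-2-methyl-6-methylideneoctan-3-yl methanesulfonate | C=C1CCCC(C)(C)[C@@]1(O[Si](CC)(CC)CC)CCC(=C)CC[C@H]([C@H](C)CO[Si](c1ccccc1)(c1ccccc1)C(C)(C)C)OS(C)(=O)=O | intermediate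
21 | tert-butyl{[(2R,3S)-8-[(1S)-2,2-dimethyl-6-methylidene-1-(triethylsilyloxy)cyclohexyl]-3-hydroperoxy-2-methyl-6-methylideneoctyl]oxy}diphenylsilane | C=C1CCCC(C)(C)[C@@]1(O[Si](CC)(CC)CC)CCC(=C)CC[C@@H]([C@H](C)CO[Si](c1ccccc1)(c1ccccc1)C(C)(C)C)OO | intermediate
22 | 6-[(trifluoroacetoxy)mercuriomethyl] analogue of 23, same configuration (not isolated) | C=C1CCCC(C)(C)[C@@]1(O[Si](CC)(CC)CC)CC[C@@]1(C[Hg]OC(=O)C(F)(F)F)CC[C@@H]([C@H](C)CO[Si](c2ccccc2)(c2ccccc2)C(C)(C)C)OO1 | intermediate
23 | tert-butyl{(2R)-2-[(3S,6R)-6-{2-[(1S)-2,2-dimethyl-6-methylidene-1-(triethylsilyloxy)cyclohexyl]ethyl}-6-methyl-1,2-dioxan-3-yl]propoxy}diphenylsilane | C=C1CCCC(C)(C)[C@@]1(O[Si](CC)(CC)CC)CC[C@@]1(C)CC[C@@H]([C@H](C)CO[Si](c2ccccc2)(c2ccccc2)C(C)(C)C)OO1 | intermediate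
24 | (2R)-2-[(3S,6R)-6-{2-[(1S)-1-hydroxy-2,2-dimethyl-6-methylidenecyclohexyl]ethyl}-6-methyl-1,2-dioxan-3-yl]propan-1-ol | C=C1CCCC(C)(C)[C@@]1(O)CC[C@@]1(C)CC[C@@H]([C@H](C)CO)OO1 | intermediate
25 | (2S)-2-[(3S,6R)-6-{2-[(1S)-1-hydroxy-2,2-dimethyl-6-methylidenecyclohexyl]ethyl}-6-methyl-1,2-dioxan-3-yl]propanoic acid | C=C1CCCC(C)(C)[C@@]1(O)CC[C@@]1(C)CC[C@@H]([C@H](C)C(=O)O)OO1 | intermediate
26 | methyl (2S)-2-[(3S,6R)-6-{2-[(1S)-1-hydroxy-2,2-dimethyl-6-methylidenecyclohexyl]ethyl}-6-methyl-1,2-dioxan-3-yl]propanoate | C=C1CCCC(C)(C)[C@@]1(O)CC[C@@]1(C)CC[C@@H]([C@H](C)C(=O)OC)OO1 | target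

**Step count and risks**
Total step count: 17. Longest linear sequence: 17 steps (1 and 2 to 26).

Steps most likely to fail:

Step 1 (proposed new method). The fusion of two cationic events in one flask may break down through attack at the tertiary terminus of the prenyl cation, through O- instead of C-alkylation in the closure, or through cationic oligomerisation of the alkene. The fallback is the stepwise, known sequence; it sets out from 1 and returns to the route at 5. Methyl acetoacetate is deprotonated twice (NaH, then n-BuLi, THF, 0 °C) to its dianion, sodium lithium 1-methoxy-1,3-dioxobutane-2,4-diide F1. F1 is alkylated at its terminal carbon by 1 to give 4, now isolated, and SnCl4 in CH2Cl2 (0 °C → rt) cyclises 4 to 5.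

Step 13. Substitution at the β-branched secondary mesylate may be slow, so that elimination and further alkylation of the product hydroperoxide take over. The fallback switches to a masked hydroperoxide and a better leaving group; it sets out from 19 and returns at 21. Compound 19 is converted (Tf2O, 2,6-lutidine, CH2Cl2, −78 °C) into (2R,3R)-1-[tert-butyl(diphenyl)silyloxy]-8-[(1S)-2,2-dimethyl-6-methylidene-1-(triethylsilyloxy)cyclohexyl]-2-methyl-6-methylideneoctan-3-yl trifluoromethanesulfonate F2. F2 alkylates the potassium salt of 2-methoxyprop-2-yl hydroperoxide (KOt-Bu, THF, −20 °C; the reagent is made by ozonolysis of 2,3-dimethylbut-2-ene in methanol) with inversion, giving the mixed peroxyketal tert-butyl{[(2R,3S)-8-[(1S)-2,2-dimethyl-6-methylidene-1-(triethylsilyloxy)cyclohexyl]-3-[(2-methoxypropan-2-yl)peroxy]-2-methyl-6-methylideneoctyl]oxy}diphenylsilane F3. Aqueous acetic acid in THF then releases 21.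

Step 14. Facial selectivity at C6 in the mercurinium closure may be low, the ring methylene may be mercurated, and the β-peroxyalkyl radical of the demercuration may fragment with loss of the peroxide. The fallback reverses the order of C–O bond formation and closes the ring by substitution; it sets out from 20, replaces steps 13 and 14, and returns at 23. Intermolecular Markovnikov hydroperoxymercuration of the unhindered chain alkene of 20 (Hg(OAc)2, 50 % H2O2, CH2Cl2; then NaBH4, aq NaOH) should give the tertiary hydroperoxide (2R,3R,6R)-1-[tert-butyl(diphenyl)silyloxy]-8-[(1S)-2,2-dimethyl-6-methylidene-1-(triethylsilyloxy)cyclohexyl]-6-hydroperoxy-2,6-dimethyloctan-3-yl methanesulfonate F4 together with its C6 epimer, which is separated at this stage. KOt-Bu with 18-crown-6 in toluene then closes the 1,2-dioxane by 6-exo-tet SN2 displacement of the mesylate, with inversion at C3, to give 23.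

**Further compounds**
F1 | step 1 | sodium lithium 1-methoxy-1,3-dioxobutane-2,4-diide (dianion of methyl acetoacetate) | [Na+].[Li+].[CH2-]C(=O)[CH-]C(=O)OC
F2 | step 13 | (2R,3R)-1-[tert-butyl(diphenyl)silyloxy]-8-[(1S)-2,2-dimethyl-6-methylidene-1-(triethylsilyloxy)cyclohexyl]-2-methyl-6-methylideneoctan-3-yl trifluoromethanesulfonate | C=C1CCCC(C)(C)[C@@]1(O[Si](CC)(CC)CC)CCC(=C)CC[C@H]([C@H](C)CO[Si](c1ccccc1)(c1ccccc1)C(C)(C)C)OS(=O)(=O)C(F)(F)F
F3 | step 13 | tert-butyl{[(2R,3S)-8-[(1S)-2,2-dimethyl-6-methylidene-1-(triethylsilyloxy)cyclohexyl]-3-[(2-methoxypropan-2-yl)peroxy]-2-methyl-6-methylideneoctyl]oxy}diphenylsilane | C=C1CCCC(C)(C)[C@@]1(O[Si](CC)(CC)CC)CCC(=C)CC[C@@H]([C@H](C)CO[Si](c1ccccc1)(c1ccccc1)C(C)(C)C)OOC(C)(C)OC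
F4 | step 14 | (2R,3R,6R)-1-[tert-butyl(diphenyl)silyloxy]-8-[(1S)-2,2-dimethyl-6-methylidene-1-(triethylsilyloxy)cyclohexyl]-6-hydroperoxy-2,6-dimethyloctan-3-yl methanesulfonate | C=C1CCCC(C)(C)[C@@]1(O[Si](CC)(CC)CC)CC[C@](C)(OO)CC[C@H]([C@H](C)CO[Si](c1ccccc1)(c1ccccc1)C(C)(C)C)OS(C)(=O)=O
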